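The alpha run cannot make more target than its reagent allows. One target takes one reagent, and c(reagent) at the start is 0.0830 M against 0.750 M of starting material, so the ceiling is 11.1 % of the starting material charged. Reagent is the limiting reagent here, and I keep its books.

| setting | zeta | theta | epsilon | delta | alpha |
|---|---|---|---|---|---|
| starting material | 0.250 M | 0.130 M | 0.380 M | 0.250 M | 0.750 M |
| reagent | 0.250 M | 0.130 M | 0.250 M | 0.120 M | 0.0830 M |
| time |  |  |  |  | 33 min |

| zeta run: time / min | zeta run: [target] / M | theta run: time / min | theta run: [target] / M | epsilon run: time / min | epsilon run: [target] / M | delta run: time / min | delta run: [target] / M |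
|---|---|---|---|---|---|---|---|
| 1.3 | 0.0224 | 1.3 | 0.0091 | 1.3 | 0.0299 | 1.3 | 0.0127 |
| 2.1 | 0.0324 | 2.1 | 0.0118 | 2.1 | 0.0466 | 2.1 | 0.0175 |
| 3.3 | 0.0495 | 3.3 | 0.0169 | 3.3 | 0.0683 | 3.3 | 0.0279 |
| 5.2 | 0.0714 | 5.2 | 0.0243 | 5.2 | 0.0901 | 5.2 | 0.0388 |
| 8.3 | 0.0897 | 8.3 | 0.0355 | 8.3 | 0.1161 | 8.3 | 0.0524 |
| 13 | 0.1054 | 13 | 0.0433 | 13 | 0.1344 | 13 | 0.0650 |
| 21 | 0.1186 | 21 | 0.0586 | 21 | 0.1513 | 21 | 0.0713 |
| 33 | 0.1241 | 33 | 0.0571 | 33 | 0.1551 | 33 | 0.0825 |

(standard deviation of a reading: 0.002 M)

- order of the initial rate in [reagent], near the charge of the zeta run, the rate being that where two percent of its starting material are target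
- order of the initial rate in [starting material], near the charge of the zeta run, the rate being that where two percent of its starting material are target (one fixed amount of target, the same in the runs compared)
- target in the alpha run at 33 min, as a share of the starting material charged

- Overall: starting material + reagent -> target.
- Constant volume, constant temperature.
- The analysis sees a species whether free or bound.
- "The second partner" is reagent.
- An order is taken over about fifteen percent of the charge, up and down.

The first entry is reagent still unused at 33 min. I take the zeta reading at 3.3 min as a second-order slope and apply it to the alpha charge, where the excess of starting material makes the loss of reagent roughly pseudo-first-order. That gives the reagent a life of 5.56 min, so about 0.263 % stands unused at the end.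

The second entry is the keep, the target made per reagent charged. At 33 min the delta run keeps 68.8 %, with target at 33.0 % of its starting material. The epsilon run keeps 62.0 %, less than the delta run, with that ratio at 40.8 %. The delta run is still climbing, so this is rough. I read the fall as target competing with starting material for reagent and draw a straight line through both runs. Its slope, the drag, is 0.859, and it meets zero target at 97.1 %, the clean keep: the share of reagent reaching target with no target in the way.

The alpha ratio depends on the answer, so I go round. The clean keep lowers itself to 87.9 %, and putting that back gives 88.7 %. The books close with that share as target, the small unused share, and 11.0 % lost to side paths. My figure is 9.82 % of the starting material.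

The forecast gives a reagent order of 0.77, a starting-material order of 0.77 and 9.5 % target, holding that “reagent is limiting and the run is fast”. Its target figure is lower than mine.

The simulation gives a reagent order of 1.0, a starting-material order of 0.79 and 9.22 % target.

    starting material + reagent → target (0.4890 L mol⁻¹ min⁻¹)
    starting material + reagent → side product (0.06600 L mol⁻¹ min⁻¹)
    2 starting material ⇌ idle substrate dimer, settled at all times (1.280 L mol⁻¹)
    target + reagent → side product (0.1482 L mol⁻¹ min⁻¹)

The alpha keep comes to 83.1 %, less than my 88.7 %, and the reagent order stands above the forecast's. On the zeta run, with equal charges, the clean keep and the drag give 0.131 M of target, and the reading at 33 min is 0.1241 M. Near the zeta charge the order in starting material is 0.79 because pairs of starting material join as idle substrate dimer, and the same run without that joining gives 1.0.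

Readings and results were generated by integration with made-up constants; scatter was added.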